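# Proposed total synthesis of CNP0108778.1 by a carbenoid C–H insertion route

Numbering: eudesmane locants throughout; unprimed for the decalin half, primed for the lactone half. Compounds are numbered 1–31 in the order of the steps.

## Analysis of the target

The target is made of two C15 halves joined by a spiro 3,4-dihydro-2H-pyran (ring D: O–C12=C11–C13–C13'–C11'). The unprimed half is a cis-fused decalin (rings A and B) with the exocyclic C4=C15 methylene and the angular C10 methyl; H5, the C10 methyl and the C7–C11 bond lie on one face (5S,7S,10S). The primed half is the eudesm-5-en-8β,12-olide skeleton of alantolactone: rings A' and B' with the trisubstituted C5'=C6' alkene, the C4' and C10' methyl groups cis to each other, and a γ-lactone (ring C') cis-fused at C7'–C8' on the face of the C10' methyl (4'S,7'S,8'R,10'R). C11' is the spiro centre (11'R), a fully substituted α-oxygenated lactone carbon whose ether oxygen lies on the face of H7' and H8'. The eight stereocentres form two groups (three and five) that are too far apart to control each other, so each half has to be made as a single enantiomer. Sensitive groups are the enol ether C11=C12–O and the C4=C15 alkene (acid), the C5'=C6' alkene, which moves into conjugation as soon as a ketone sits next to C7', and the cis-4',10'-dimethyl array, which is expected to be the less stable C4' epimer whenever C4' is enolisable. The hard part is the cis-lactone with its allylic C7' centre, which has to be made without disturbing C5'=C6', and the union of two hindered halves at a quaternary carbon. The strategy rests on the C7'–C11' bond of ring C': C7' is an allylic methine flanked by C6' and by the oxygen-bearing C8', so the two lactone carbons C12' and C11' can be hung on O8' as an ester and joined to C7' through its C–H bond.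

## Retrosynthetic reasoning

**31 to 15 and 30.** Ring D is opened by a retro-oxa-Diels–Alder reaction that cuts O–C11' and C13–C13'. This is the only pair of bonds whose cleavage returns two stable C15 halves at their final oxidation level, the α-methylene lactone 15 and the 2-substituted acrolein 30. Forward, the cycloaddition has to form one stereocentre only (C11') and must outrun self-dimerisation of 30.

**15 to 13.** The exocyclic C13' methylene is removed, leaving the saturated lactone 13. A conjugated methylene would not survive carbenoid chemistry, so it is put on last, through the hydroxymethylidene lactone 14.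

**13 to 12 (key disconnection).** The C7'–C11' bond is cut, which leads to the diazoacetate 12 on O8'. Cutting here rather than at C8'–O or C11'–C12' means that C7' needs no functional group other than its hydrogen. In particular no ketone is ever placed beside C7', which would draw C5'=C6' into conjugation. Forward, the carbenoid has to pick the C7'–H bond on the face of O8'.

**12 to 10.** The ester C–O bond is cut; the diazoacetate comes from the homoallylic alcohol 10 through the bromoacetate 11.

**10 to 9 to 8.** The C5'=C6' double bond is cut (metathesis), giving the diene-ol 9. The trisubstituted alkene is thus formed exactly where it has to stay, without an enone intermediate. Cutting C7'–C8' in 9 leads to aldehyde 8, so that the C8' carbinol configuration can be set by a chiral allyl–boron reagent.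

**8 to 7 to 5.** The C9'–C10' bond is cut as a [3,3] shift, which leads back to the allylic alcohol 5. Forward, the quaternary C10' is made on the alkene face opposite the C4' methyl, and the exocyclic alkene needed for the metathesis appears in the same step. The carbinol carbon of 5 is only a handle: it steers the rearrangement and leaves in the metathesis.

**5 to 4 to 3 to 1.** The one-carbon handle is removed by way of the ester 4 and the enol triflate 3. The single stereocentre C4' then traces back to the meso ketone 1, in which a chiral base can tell the two α-hydrogens apart.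

**30 to 29 to 27 to 26.** Functional-group changes only: oxidation level at C12, removal of the C9 carbonyl and of the silyl group.

**26 to 24 to 20 and 22.** Ring A is cut at C1–C10 and C4–C5, which returns the enone 20 and the four-carbon bromo-chloro-alkene 22. Forward, C5 is set trans to the C7 side chain by conjugate addition and C10 cis to C5 by ring closure. All three stereocentres of this half therefore derive from the one stereocentre of carvone 16, and the exocyclic methylene comes with the reagent.

**20 to 19 to 17 to 16; 22 to 21.** The allylic oxygen on the side chain is introduced at the carvone stage (16), because later the two 1,1-disubstituted alkenes could not be told apart. Reagent 22 comes from the alkyne 21.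

## Alternatives that were turned down

**Alternative 1:** The decalin half would be cut at C5–C10 and C6–C7, so that rings A and B form in one intramolecular Diels–Alder reaction of the acyclic trienone A1, giving the cis-fused octalinone A2.
- For: both rings and all three stereocentres of this half arise in one step from a chain. A chiral Lewis acid on the ketone could set the absolute configuration without a chiral-pool atom, and the cis fusion follows from the Z geometry at C10.
- Against: the diene terminus C10 is fully substituted and Z-configured. Such dienes reach the s-cis conformer with difficulty and tend to undergo 1,5-hydrogen shifts, so the bond that creates the quaternary centre is the slow one. A1 needs a stereodefined trisubstituted Z-alkene. A2 still lacks C15 (an olefination at a C4 ketone whose neighbour C5 is epimerisable), carries a C8=C9 double bond that has to be saturated selectively, and its two-carbon side chain must still be turned into the acrolein.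
- Comparison: for ring construction and for catalytic enantiocontrol of the decalin this idea is the stronger one. It leaves the lactone half, which is the harder half, untouched. The chosen plan takes C7 from 16, sets C5 and C10 by two substrate-controlled steps, delivers the methylene with the annulating reagent, and keeps its one uncertain step on the lactone half.

**Alternative 2:** Ring B' would be cut at C9'–C10' and closed by thermal disrotatory 6π electrocyclisation of the (Z)-triene A3, giving the silyl dienol ether A4.
- For: it is short. The quaternary C10' and ring B' form together, and hydrolysis of A4 with kinetic α-protonation would leave C5'=C6' in place. After a hydride reduction it would reach the same octalinol as 10 in fewer steps than the sequence used here; on step count it is stronger.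
- Against: C10' is set only by the preference of the closing terminus for the face away from the C4' methyl, in a hot step in which the fully substituted terminus strains the reactive conformer. Hydrogen shifts compete, and the Z-alkene of A3 has to be made by semi-hydrogenation. C8' then depends on a face-selective hydride reduction after hydrolysis of A4, at a stage where the alkene slips into conjugation easily. The lactone bond C7'–C11' is still to be made.
- Comparison: the chosen route uses the same relay from C4' to C10', but in a [3,3] shift at 140 °C through an ordered six-membered transition state. It never has a ketone in ring B' and sets C8' by reagent control. The price is more steps and a one-carbon handle that is lost.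

**Alternative 3:** Ring D would be built at the lactone oxidation level: the enolate of ester A5 (carbon C11) is alkylated by the primary iodide A6, desilylation lets the C11' alkoxide close onto the ester, and the spiro bis-lactone A7 results. The δ-lactone carbonyl C12 must then be reduced and dehydrated to the enol ether.
- For: the union is ionic, stepwise and cold; there is no self-dimerisation; C11' is fixed on the lactone half and can be checked before the union. On control of the union it is stronger.
- Against: A6 needs a quaternary C11' with a silyloxy group and a two-carbon iodide, several steps beyond a lactone such as 13. The enolate of A5 meets a γ-lactone carbonyl in A6 (acylation, elimination). After A7, one lactone has to be half-reduced in the presence of the other and dehydrated, which is two redox steps with a chemoselectivity problem.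
- Comparison: the chosen plan offers a one-step, redox-neutral union that forms ring D at its final oxidation level, and its lactone-forming C–H insertion gives directly the α-CH2 lactone that only needs methylenation.

Key step: step 10

## Route

Remark on the chemistry (assumption): the (S,S)-lithium amide is taken to be the antipode that leads to the (S)-enolate 2, by analogy with the sense known for 4-substituted cyclohexanones; if the sense is the opposite, the (R,R)-amide is used and nothing else changes.

### Lactone half (steps 1–12)

Step 1
Reactants: 1 cis-2,6-dimethylcyclohexanone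
Product: 3 (6S)-2,6-dimethylcyclohex-1-en-1-yl trifluoromethanesulfonate, via lithium enolate 2 (not isolated)
Conditions: (S,S)-bis(1-phenylethyl)amine, n-BuLi, LiCl, THF, −78 °C; PhNTf2, −78 → 0 °C; aq. NH4Cl
Reagents that add atoms: N-phenylbis(trifluoromethanesulfonimide) PhNTf2, SMILES O=S(=O)(N(c1ccccc1)S(=O)(=O)C(F)(F)F)C(F)(F)F
Why: Asymmetric deprotonation of the meso ketone by the C2-symmetric lithium amide removes one of the two enantiotopic α-hydrogens, so the untouched methine becomes C4' (S); O-sulfonylation of the tetrasubstituted enolate then fixes the double bond at C5'=C10'. LiCl is added because the mixed amide–chloride aggregate should keep the selection high when the electrophile is added afterwards.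

Step 2
Reactants: 3 (6S)-2,6-dimethylcyclohex-1-en-1-yl trifluoromethanesulfonate
Product: 4 methyl (6S)-2,6-dimethylcyclohex-1-ene-1-carboxylate
Conditions: CO (1 atm), MeOH, Pd(OAc)2 (5 mol %), 1,3-bis(diphenylphosphino)propane, Et3N, DMF, 60 °C
Reagents that add atoms: carbon monoxide, SMILES [C-]#[O+]; methanol, SMILES CO
Why: Palladium-catalysed alkoxycarbonylation of an enol triflate (oxidative addition to zerovalent palladium, CO insertion, methanolysis of the acyl complex). Neither the alkenyl nor the acyl palladium species has a pathway to the allylic C4'–H, so the stereocentre should be untouched.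

Step 3
Reactants: 4 methyl (6S)-2,6-dimethylcyclohex-1-ene-1-carboxylate
Product: 5 [(6S)-2,6-dimethylcyclohex-1-en-1-yl]methanol
Conditions: i-Bu2AlH (2.5 equiv), CH2Cl2, −78 → 0 °C; aq. KNaC4H4O6
Reagents that add atoms: none
Why: 1,2-Reduction of the hindered α,β-unsaturated ester by the aluminium hydride gives the primary allylic alcohol that serves as the handle for the rearrangement.

Step 4
Reactants: 5 [(6S)-2,6-dimethylcyclohex-1-en-1-yl]methanol
Product: 7 ethyl 2-[(1R,3S)-1,3-dimethyl-2-methylidenecyclohexyl]acetate, via ketene acetal 6 (not isolated)
Conditions: MeC(OEt)3 (6 equiv), EtCO2H (10 mol %), 140 °C, EtOH distilled off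
Reagents that add atoms: triethyl orthoacetate, SMILES CC(OCC)(OCC)OCC
Why: Johnson–Claisen rearrangement: orthoester exchange and loss of ethanol give ketene acetal 6, whose [3,3] shift forms C9'–C10' and moves the double bond out of the ring. The C4' methyl is pseudoaxial next to the substituted C5' (allylic strain), so the six-membered array should pass over the opposite face of C5'=C10', which places the C10' methyl cis to the C4' methyl (1R,3S). From here on C4' is never α to a carbonyl group.

Step 5
Reactants: 7 ethyl 2-[(1R,3S)-1,3-dimethyl-2-methylidenecyclohexyl]acetate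
Product: 8 2-[(1R,3S)-1,3-dimethyl-2-methylidenecyclohexyl]acetaldehyde
Conditions: i-Bu2AlH (1.1 equiv), toluene, −78 °C; MeOH, then aq. KNaC4H4O6
Reagents that add atoms: none
Why: Partial reduction of the ester at −78 °C should stop at the tetrahedral aluminium hemiacetal, which gives the aldehyde on work-up.

Step 6
Reactants: 8 2-[(1R,3S)-1,3-dimethyl-2-methylidenecyclohexyl]acetaldehyde
Product: 9 (2S)-1-[(1R,3S)-1,3-dimethyl-2-methylidenecyclohexyl]pent-4-en-2-ol
Conditions: (−)-Ipc2B(allyl) (1.3 equiv), Et2O, −78 °C; NaOH, H2O2, 0 °C → rt
Reagents that add atoms: (−)-B-allyldiisopinocampheylborane, SMILES C=CCB([C@@H]1C[C@@H]2C[C@@H](C2(C)C)[C@H]1C)[C@@H]1C[C@@H]2C[C@@H](C2(C)C)[C@H]1C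
Why: Asymmetric allylboration through a chair Zimmerman–Traxler transition state. The isopinocampheyl groups derived from (+)-α-pinene send the allyl group to the Si face of the aldehyde, which gives the (2S)-carbinol (the later 8'β-oxygen) under reagent control, independent of the remote C10' centre. Any enantiomeric aldehyde left from step 1 becomes a diastereomer here and can be removed by chromatography.

Step 7
Reactants: 9 (2S)-1-[(1R,3S)-1,3-dimethyl-2-methylidenecyclohexyl]pent-4-en-2-ol
Product: 10 (2S,5S,8aR)-5,8a-dimethyl-1,2,3,5,6,7,8,8a-octahydronaphthalen-2-ol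
Conditions: second-generation Grubbs catalyst RuCl2(=CHPh)(H2IMes)(PCy3) (5 mol %), 1,4-benzoquinone (10 mol %), toluene (5 mM), 80 °C
Reagents that add atoms: none
Why: Ring-closing olefin metathesis between the exocyclic 1,1-disubstituted alkene and the terminal vinyl group closes ring B' as the trisubstituted C5'=C6' alkene; six-membered ring formation and loss of a gas drive it. Benzoquinone is added to suppress ruthenium hydride migration of the exocyclic double bond toward C4'.

Step 8
Reactants: 10 (2S,5S,8aR)-5,8a-dimethyl-1,2,3,5,6,7,8,8a-octahydronaphthalen-2-ol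
Product: 11 (2S,5S,8aR)-5,8a-dimethyl-1,2,3,5,6,7,8,8a-octahydronaphthalen-2-yl bromoacetate
Conditions: BrCH2COBr, pyridine, CH2Cl2, 0 °C
Reagents that add atoms: bromoacetyl bromide, SMILES BrCC(Br)=O
Why: Acylation of the secondary alcohol by the acid bromide; pyridine takes up the acid.

Step 9
Reactants: 11 (2S,5S,8aR)-5,8a-dimethyl-1,2,3,5,6,7,8,8a-octahydronaphthalen-2-yl bromoacetate
Product: 12 (2S,5S,8aR)-5,8a-dimethyl-1,2,3,5,6,7,8,8a-octahydronaphthalen-2-yl diazoacetate
Conditions: TsNHNHTs (2 equiv), DBU (5 equiv), THF, 0 °C
Reagents that add atoms: N,N'-ditosylhydrazine, SMILES Cc1ccc(cc1)S(=O)(=O)NNS(=O)(=O)c1ccc(C)cc1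
Why: N-Alkylation of the ditosylhydrazine by the bromoacetate and two base-induced losses of sulfinate (a Bamford–Stevens-type elimination) give the diazoacetate under conditions that a hindered ester tolerates.

Step 10
Reactants: 12 (2S,5S,8aR)-5,8a-dimethyl-1,2,3,5,6,7,8,8a-octahydronaphthalen-2-yl diazoacetate
Product: 13 (3aS,5S,8aR,9aR)-5,8a-dimethyl-3a,5,6,7,8,8a,9,9a-octahydronaphtho[2,3-b]furan-2(3H)-one
Conditions: Rh2(OAc)4 (1 mol %), CH2Cl2, 40 °C, 12 added over 10 h
Reagents that add atoms: none
Why: Rh2(OAc)4 adds to the diazo carbon of 12, N2 leaves and an electrophilic rhodium carbenoid on C11' results, which inserts into the C7'–Hβ bond in one step through a three-centre, hydride-transfer-like transition state, forming C7'–C11' with retention at C7'. The closest known reaction type is the dirhodium-catalysed intramolecular C–H insertion of cyclohexyl diazoacetates, which gives cis-fused γ-butyrolactones. Ring C' closes by 1,5-insertion (C11' onto the C–H bond γ to the ester oxygen), the five-membered mode that diazoacetates prefer over β-lactone formation at C8'–H or larger rings. The new stereocentre C7' is set by the C8' oxygen: in the half-chair with the ester axial on the β face the carbenoid lies next to the equatorial C7'–Hβ bond, the geometry from which cyclohexyl esters give cis lactones, so C11' ends up cis to O8'. Between the two γ positions, C7'–H is allylic and electron-rich whereas C9'–H is neopentyl and screened by the axial C10' methyl. Addition to C5'=C6' is the main competitor, since homoallylic diazo esters can cyclopropanate; here it would have to occur on the β face of C5', which is flanked by the C4' and C10' methyl groups, and would give a bridged oxatricycle, and an acetate rather than a carboxamidate catalyst is chosen because carboxylate carbenoids lean toward insertion. A trans-fused lactone can arise only from the ring-flipped conformer with an equatorial ester attacking C7'–Hα, so the cis/trans outcome is the point to check first; slow addition keeps the carbenoid concentration low and should suppress carbene dimers.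

Step 11
Reactants: 13 (3aS,5S,8aR,9aR)-5,8a-dimethyl-3a,5,6,7,8,8a,9,9a-octahydronaphtho[2,3-b]furan-2(3H)-one
Product: 14 (3aR,5S,8aR,9aR)-3-(hydroxymethylidene)-5,8a-dimethyl-3a,5,6,7,8,8a,9,9a-octahydronaphtho[2,3-b]furan-2(3H)-one
Conditions: NaH, HCO2Et, EtOH (cat.), THF, 0 °C → rt; 1 M HCl
Reagents that add atoms: ethyl formate, SMILES CCOC=O
Why: Crossed Claisen condensation of the lactone enolate with the formate ester; the product should be isolated as its stable enol, and C7' is not enolisable.

Step 12
Reactants: 14 (3aR,5S,8aR,9aR)-3-(hydroxymethylidene)-5,8a-dimethyl-3a,5,6,7,8,8a,9,9a-octahydronaphtho[2,3-b]furan-2(3H)-one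
Product: 15 (+)-alantolactone, (3aR,5S,8aR,9aR)-5,8a-dimethyl-3-methylidene-3a,5,6,7,8,8a,9,9a-octahydronaphtho[2,3-b]furan-2(3H)-one
Conditions: aq. CH2O (37 %), K2CO3, THF, rt
Reagents that add atoms: formaldehyde, SMILES C=O
Why: Aldol addition of the formyl lactone to formaldehyde, followed by formyl transfer to the new oxygen and loss of formate, gives the exocyclic methylene (deformylative α-methylenation). The mild carbonate base should not move the new double bond into the ring.

### Enal half (steps 13–21)

Step 13
Reactants: 16 (R)-(−)-carvone
Product: 17 (5R)-5-(3-chloroprop-1-en-2-yl)-2-methylcyclohex-2-en-1-one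
Conditions: Ca(OCl)2, CO2 (solid), CH2Cl2–H2O, 0 °C
Reagents that add atoms: calcium hypochlorite Ca(OCl)2, SMILES [Ca+2].[O-]Cl.[O-]Cl
Why: Ene-type allylic chlorination by HOCl generated in the flask: the electron-rich 1,1-disubstituted alkene reacts with transposition to the allylic chloride, whereas the enone alkene is inert. The stereocentre (the later C7) is not involved.

Step 14
Reactants: 17 (5R)-5-(3-chloroprop-1-en-2-yl)-2-methylcyclohex-2-en-1-one
Product: 19 (5R)-5-(3-hydroxyprop-1-en-2-yl)-2-methylcyclohex-2-en-1-one, via allylic acetate 18 (not isolated)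
Conditions: KOAc, DMF, 60 °C; then K2CO3 (cat.), MeOH, rt
Reagents that add atoms: potassium acetate KOAc, SMILES CC(=O)[O-].[K+]
Why: SN2 displacement of the primary allylic chloride by acetate, then carbonate-catalysed transesterification with methanol, frees the alcohol without touching the enone.

Step 15
Reactants: 19 (5R)-5-(3-hydroxyprop-1-en-2-yl)-2-methylcyclohex-2-en-1-one
Product: 20 (5R)-5-{3-[(tert-butyldimethylsilyl)oxy]prop-1-en-2-yl}-2-methylcyclohex-2-en-1-one
Conditions: TBSCl, imidazole, DMF, rt
Reagents that add atoms: tert-butyldimethylsilyl chloride, SMILES CC(C)(C)[Si](C)(C)Cl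
Why: Silylation of the primary allylic alcohol; the silyl ether is inert to the organocopper and alkoxide steps that follow.

Step 16
Reactants: 21 5-chloropent-1-yne
Product: 22 2-bromo-5-chloropent-1-ene
Conditions: Et4N+ HBr2− (from Et4NBr and HBr), CH2Cl2, 40 °C
Reagents that add atoms: hydrogen bromide (as tetraethylammonium hydrogen dibromide), SMILES Br
Why: Markovnikov hydrobromination of the terminal alkyne by the hydrogen dibromide salt gives the 2-bromoalkene; the alkyl chloride is not affected.

Step 17
Reactants: 20 (5R)-5-{3-[(tert-butyldimethylsilyl)oxy]prop-1-en-2-yl}-2-methylcyclohex-2-en-1-one; 22 2-bromo-5-chloropent-1-ene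
Product: 24 (3R,5R)-5-{3-[(tert-butyldimethylsilyl)oxy]prop-1-en-2-yl}-3-(5-chloropent-1-en-2-yl)-2-methylcyclohexan-1-one (both C2 epimers), via Grignard reagent 23 (not isolated)
Conditions: 22, Mg, THF, 40 °C; then CuBr·SMe2 (10 mol %), 20, THF, −78 → −30 °C; aq. NH4Cl
Reagents that add atoms: none
Why: Magnesium inserts into the alkenyl C–Br bond in preference to the alkyl C–Cl bond. Copper-catalysed conjugate addition then delivers the alkenyl group to the β-carbon of the enone (the later C5) anti to the C7 substituent, as in cuprate additions to carvone. The α-carbon forms as a mixture of epimers, which does not matter because it is enolised again in step 18.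

Step 18
Reactants: 24 (3R,5R)-5-{3-[(tert-butyldimethylsilyl)oxy]prop-1-en-2-yl}-3-(5-chloropent-1-en-2-yl)-2-methylcyclohexan-1-one
Product: 26 (3R,4aS,8aR)-3-{3-[(tert-butyldimethylsilyl)oxy]prop-1-en-2-yl}-8a-methyl-5-methylideneoctahydronaphthalen-1(2H)-one (cis-fused), via potassium enolate 25 (not isolated)
Conditions: t-BuOK, t-BuOH–THF, rt
Reagents that add atoms: none
Why: Equilibrating deprotonation gives the more substituted enolate 25, which closes ring A by intramolecular C-alkylation (6-exo-tet, methylenecyclohexane annulation); the other enolate could only form an eight-membered ring and returns by proton exchange. The new C10–C1 bond has to form along the axis of the enolate p-orbital, which the chain on C5 can reach only on its own face, so the decalin should be cis-fused, with the C10 methyl, H5 and the C7 side chain on one face.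

Step 19
Reactants: 26 (3R,4aS,8aR)-3-{3-[(tert-butyldimethylsilyl)oxy]prop-1-en-2-yl}-8a-methyl-5-methylideneoctahydronaphthalen-1(2H)-one
Product: 27 (3R,4aS,8aR)-3-(3-hydroxyprop-1-en-2-yl)-8a-methyl-5-methylideneoctahydronaphthalen-1(2H)-one
Conditions: Bu4NF, THF, rt
Reagents that add atoms: none
Why: Fluoride cleaves the silyl ether before the hot alkaline step, so that step 20 does not depend on how far a silyl group would survive it.

Step 20
Reactants: 27 (3R,4aS,8aR)-3-(3-hydroxyprop-1-en-2-yl)-8a-methyl-5-methylideneoctahydronaphthalen-1(2H)-one
Product: 29 2-[(2S,4aS,8aS)-4a-methyl-8-methylidenedecahydronaphthalen-2-yl]prop-2-en-1-ol, via hydrazone 28 (not isolated)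
Conditions: N2H4·H2O, KOH, diethylene glycol, argon, 130 °C, then 200 °C
Reagents that add atoms: none
Why: Wolff–Kishner reduction (Huang-Minlon procedure): hydrazone 28 forms at 130 °C and loses N2 at 200 °C, which turns the C9 carbonyl beside the quaternary C10 into CH2. No stereocentre is α to this carbonyl, and air is excluded so that no diimide forms that could reduce the two 1,1-disubstituted alkenes.

Step 21
Reactants: 29 2-[(2S,4aS,8aS)-4a-methyl-8-methylidenedecahydronaphthalen-2-yl]prop-2-en-1-ol
Product: 30 2-[(2S,4aS,8aS)-4a-methyl-8-methylidenedecahydronaphthalen-2-yl]prop-2-enal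
Conditions: MnO2 (activated), CH2Cl2, rt
Reagents that add atoms: none
Why: MnO2 oxidises the primary allylic alcohol selectively to the 2-substituted acrolein and should leave the isolated exocyclic alkene alone.

### Union (step 22)

Step 22
Reactants: 15 (+)-alantolactone; 30 2-[(2S,4aS,8aS)-4a-methyl-8-methylidenedecahydronaphthalen-2-yl]prop-2-enal
Product: 31 target CNP0108778.1 (5S,7S,10S,4'S,7'S,8'R,10'R,11'R)
Conditions: threefold excess of the lactone partner, toluene (1 M), BHT (cat.), 130 °C, sealed tube
Reagents that add atoms: none
Why: Thermal oxa-Diels–Alder reaction in which O=C12–C11=C13 of 30 is the heterodiene and C11'=C13' of 15 the 2π partner, of the type known from the dimerisation of 2-alkylacroleins: the two methylene carbons bond first and the oxygen closes onto the carbonyl-bearing carbon, which gives the required O–C11' and C13–C13' bonds. The heterodiene should approach the convex α face of the cis-fused lactone (the face of H7' and H8'), which sets the only new stereocentre C11' as required. The excess of 15, which is recovered unchanged, is meant to hold back self-dimerisation of 30.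

## Compound list

1 | cis-2,6-dimethylcyclohexanone (meso) | C[C@H]1CCC[C@@H](C)C1=O | starting material
2 | lithium (6S)-2,6-dimethylcyclohex-1-en-1-olate | CC1=C(O[Li])[C@@H](C)CCC1 | intermediate
3 | (6S)-2,6-dimethylcyclohex-1-en-1-yl trifluoromethanesulfonate | CC1=C(OS(=O)(=O)C(F)(F)F)[C@@H](C)CCC1 | intermediate
4 | methyl (6S)-2,6-dimethylcyclohex-1-ene-1-carboxylate | CC1=C(C(=O)OC)[C@@H](C)CCC1 | intermediate
5 | [(6S)-2,6-dimethylcyclohex-1-en-1-yl]methanol | CC1=C(CO)[C@@H](C)CCC1 | intermediate
6 | 1-ethoxy-1-{[(6S)-2,6-dimethylcyclohex-1-en-1-yl]methoxy}ethene (ketene acetal) | CC1=C(COC(=C)OCC)[C@@H](C)CCC1 | intermediate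
7 | ethyl 2-[(1R,3S)-1,3-dimethyl-2-methylidenecyclohexyl]acetate | CCOC(=O)C[C@@]1(C)CCC[C@H](C)C1=C | intermediate
8 | 2-[(1R,3S)-1,3-dimethyl-2-methylidenecyclohexyl]acetaldehyde | O=CC[C@@]1(C)CCC[C@H](C)C1=C | intermediate
9 | (2S)-1-[(1R,3S)-1,3-dimethyl-2-methylidenecyclohexyl]pent-4-en-2-ol | C=CC[C@H](O)C[C@@]1(C)CCC[C@H](C)C1=C | intermediate
10 | (2S,5S,8aR)-5,8a-dimethyl-1,2,3,5,6,7,8,8a-octahydronaphthalen-2-ol (4',10'-dimethyl-Δ5'-octalin-8'β-ol) | O[C@@H]1C[C@@]2(C)CCC[C@H](C)C2=CC1 | intermediate
11 | (2S,5S,8aR)-5,8a-dimethyl-1,2,3,5,6,7,8,8a-octahydronaphthalen-2-yl bromoacetate | BrCC(=O)O[C@@H]1C[C@@]2(C)CCC[C@H](C)C2=CC1 | intermediate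
12 | (2S,5S,8aR)-5,8a-dimethyl-1,2,3,5,6,7,8,8a-octahydronaphthalen-2-yl diazoacetate | [N-]=[N+]=CC(=O)O[C@@H]1C[C@@]2(C)CCC[C@H](C)C2=CC1 | intermediate
13 | (3aS,5S,8aR,9aR)-5,8a-dimethyl-3a,5,6,7,8,8a,9,9a-octahydronaphtho[2,3-b]furan-2(3H)-one (alantolactone lacking C13') | O=C1O[C@@H]2C[C@@]3(C)CCC[C@H](C)C3=C[C@@H]2C1 | intermediate
14 | (3aR,5S,8aR,9aR)-3-(hydroxymethylidene)-5,8a-dimethyl-3a,5,6,7,8,8a,9,9a-octahydronaphtho[2,3-b]furan-2(3H)-one | O=C1O[C@@H]2C[C@@]3(C)CCC[C@H](C)C3=C[C@@H]2C1=CO | intermediate
15 | (+)-alantolactone | O=C1O[C@@H]2C[C@@]3(C)CCC[C@H](C)C3=C[C@@H]2C1=C | intermediate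
16 | (R)-(−)-carvone | CC1=CC[C@@H](C(C)=C)CC1=O | starting material
17 | (5R)-5-(3-chloroprop-1-en-2-yl)-2-methylcyclohex-2-en-1-one | CC1=CC[C@@H](C(CCl)=C)CC1=O | intermediate
18 | 2-[(1R)-4-methyl-5-oxocyclohex-3-en-1-yl]prop-2-en-1-yl acetate | CC1=CC[C@@H](C(COC(C)=O)=C)CC1=O | intermediate
19 | (5R)-5-(3-hydroxyprop-1-en-2-yl)-2-methylcyclohex-2-en-1-one | CC1=CC[C@@H](C(CO)=C)CC1=O | intermediate
20 | (5R)-5-{3-[(tert-butyldimethylsilyl)oxy]prop-1-en-2-yl}-2-methylcyclohex-2-en-1-one | CC1=CC[C@@H](C(CO[Si](C)(C)C(C)(C)C)=C)CC1=O | intermediate
21 | 5-chloropent-1-yne | C#CCCCCl | starting material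
22 | 2-bromo-5-chloropent-1-ene | C=C(Br)CCCCl | intermediate
23 | (5-chloropent-1-en-2-yl)magnesium bromide | C=C([Mg]Br)CCCCl | intermediate
24 | (3R,5R)-5-{3-[(tert-butyldimethylsilyl)oxy]prop-1-en-2-yl}-3-(5-chloropent-1-en-2-yl)-2-methylcyclohexan-1-one (C2 epimers) | ClCCCC(=C)[C@@H]1C[C@@H](C(=C)CO[Si](C)(C)C(C)(C)C)CC(=O)C1C | intermediate
25 | potassium enolate of 24 (C1=C2 enolate) | ClCCCC(=C)[C@@H]1C[C@@H](C(=C)CO[Si](C)(C)C(C)(C)C)CC(O[K])=C1C | intermediate
26 | (3R,4aS,8aR)-3-{3-[(tert-butyldimethylsilyl)oxy]prop-1-en-2-yl}-8a-methyl-5-methylideneoctahydronaphthalen-1(2H)-one | C=C1CCC[C@@]2(C)C(=O)C[C@H](C(=C)CO[Si](C)(C)C(C)(C)C)C[C@@H]12 | intermediate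
27 | (3R,4aS,8aR)-3-(3-hydroxyprop-1-en-2-yl)-8a-methyl-5-methylideneoctahydronaphthalen-1(2H)-one | C=C1CCC[C@@]2(C)C(=O)C[C@H](C(=C)CO)C[C@@H]12 | intermediate
28 | hydrazone of 27 | C=C1CCC[C@@]2(C)C(=NN)C[C@H](C(=C)CO)C[C@@H]12 | intermediate
29 | 2-[(2S,4aS,8aS)-4a-methyl-8-methylidenedecahydronaphthalen-2-yl]prop-2-en-1-ol | C=C1CCC[C@@]2(C)CC[C@H](C(=C)CO)C[C@@H]12 | intermediate
30 | 2-[(2S,4aS,8aS)-4a-methyl-8-methylidenedecahydronaphthalen-2-yl]prop-2-enal | C=C1CCC[C@@]2(C)CC[C@H](C(=C)C=O)C[C@@H]12 | intermediate
31 | CNP0108778.1 | C=C1CCC[C@@]2(C)CC[C@H](C3=CO[C@@]4(CC3)C(=O)O[C@@H]3C[C@@]5(C)CCC[C@H](C)C5=C[C@@H]34)C[C@@H]12 | target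

## Step count and least certain steps

Total: 22 steps (12 for the lactone half, 9 for the enal half including reagent 22, one union). Longest linear sequence: 13 steps (steps 1–12, then 22).

**Step 10 (key step).** The carbenoid may be diverted into addition across C5'=C6' (cyclopropanation from the β face), or it may insert from the ring-flipped conformer with an equatorial ester, which would give the trans-fused lactone or attack at C9'. Homoallylic diazo esters are good cyclopropanation substrates and ring B' is conformationally mobile, so the preference argued above is not guaranteed.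

**Step 22.** Self-dimerisation of 30 by the same cycloaddition may outrun the cross-reaction, and addition to both faces of C11'=C13' is possible; both partners are electron-poor and both new bonds form at hindered carbons. The fallback is stepwise and sets out from 30 and 15. Conjugate addition of PhSeNa (from (PhSe)2 and NaBH4) to 30, followed by acetalisation with ethylene glycol, gives the seleno acetal F1. Bu3SnH and AIBN in the presence of 15 then generate the C13 radical, which adds to C13' (Giese addition) and gives the saturated lactone F2. LiN(i-Pr)2 followed by 2-(phenylsulfonyl)-3-phenyloxaziridine hydroxylates the lactone enolate from the convex face and gives the tertiary alcohol F3. TMSOTf with i-Pr2NEt finally closes O–C12 by transacetalisation and eliminates the glycol to the enol ether, which arrives at 31.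

**Step 4.** Bond formation on the face syn to the C4' methyl would give the trans-dimethyl epimer; the facial preference rests on a conformational argument only. The fallback sets C10' by catalyst control and sets out from 1 (through enolate 2). Trapping 2 with allyl chloroformate gives the allyl enol carbonate F4. Pd2(dba)3 with (R)-t-Bu-PHOX (the antipode of the ligand that delivers the 2S series of 2-allyl-2-methylcyclohexanones) then effects a decarboxylative Tsuji allylation to (2R,6S)-2-allyl-2,6-dimethylcyclohexanone F5. Lemieux–Johnson oxidation (OsO4 cat., NaIO4, 2,6-lutidine) gives the keto aldehyde F6, and (−)-Ipc2B(allyl) adds to its aldehyde group only and gives the hydroxy ketone F7. Takai–Lombardo methylenation (Zn, CH2Br2, TiCl4) of the hindered ketone returns to the route at 9. All of these steps are non-basic, because in F5 to F7 the C4' centre is α to a ketone.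

**Step 1.** Proton exchange between enolate 2 and unreacted ketone or amine before triflation may erode the enantiomeric purity, and the selection between two tertiary α-hydrogens may be modest. The fallback sets out from 1: the same lithium amide is used with TMSCl already present (internal quench, −100 °C), giving the silyl enol ether F8. This is purified, and MeLi (THF, 0 °C) regenerates 2 free of amine, which is triflated as before to reach 3.

**Step 18.** Proton transfer may lead to the unproductive enolate on the C8 side followed by intermolecular condensation, or the alkoxide may eliminate HCl from the side chain. The fallback sets out from 20 and 23: the conjugate addition is run with TMSCl present, which traps the enolate regiospecifically as the trimethylsilyl enol ether F9. MeLi in THF–DMPU then releases the amine-free lithium enolate, which closes the ring and returns to the route at 26.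

**Step 20.** At 200 °C the alkoxide medium may move the exocyclic double bonds or isomerise the allylic alkoxide, and traces of diimide would reduce the alkenes. The fallback sets out from 26, before desilylation. TsNHNH2 (EtOH, 60 °C) gives the tosylhydrazone F10, and catecholborane (CHCl3, 0 °C) followed by NaOAc·3H2O at reflux reduces it to the silyl ether F11 under mild conditions. Bu4NF then returns to the route at 29.

## Further compounds

F1 | step 22 | 2-{1-[(2S,4aS,8aS)-4a-methyl-8-methylidenedecahydronaphthalen-2-yl]-2-(phenylselanyl)ethyl}-1,3-dioxolane (C11 epimers) | c1ccccc1[Se]CC(C1OCCO1)[C@H]1CC[C@]2(C)CCCC(=C)[C@@H]2C1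
F2 | step 22 | lactone 13 carrying at C11' the 3-(1,3-dioxolan-2-yl)-3-[(2S,4aS,8aS)-4a-methyl-8-methylidenedecahydronaphthalen-2-yl]propyl chain (C11' and C11 epimers) | O=C1O[C@@H]2C[C@@]3(C)CCC[C@H](C)C3=C[C@@H]2C1CCC(C4OCCO4)[C@H]4CC[C@]5(C)CCCC(=C)[C@@H]5C4
F3 | step 22 | 11'α-hydroxy derivative of F2 | O=C1O[C@@H]2C[C@@]3(C)CCC[C@H](C)C3=C[C@@H]2[C@]1(O)CCC(C4OCCO4)[C@H]4CC[C@]5(C)CCCC(=C)[C@@H]5C4
F4 | step 4 | allyl (6S)-2,6-dimethylcyclohex-1-en-1-yl carbonate | C=CCOC(=O)OC1=C(C)CCC[C@@H]1C
F5 | step 4 | (2R,6S)-2-allyl-2,6-dimethylcyclohexan-1-one | C=CC[C@@]1(C)CCC[C@H](C)C1=O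
F6 | step 4 | 2-[(1R,3S)-1,3-dimethyl-2-oxocyclohexyl]acetaldehyde | O=CC[C@@]1(C)CCC[C@H](C)C1=O
F7 | step 4 | (2R,6S)-2-[(2S)-2-hydroxypent-4-en-1-yl]-2,6-dimethylcyclohexan-1-one | C=CC[C@H](O)C[C@@]1(C)CCC[C@H](C)C1=O
F8 | step 1 | {[(6S)-2,6-dimethylcyclohex-1-en-1-yl]oxy}trimethylsilane | CC1=C(O[Si](C)(C)C)[C@@H](C)CCC1
F9 | step 18 | trimethylsilyl enol ether of 24 (C1=C2 enol ether) | ClCCCC(=C)[C@@H]1C[C@@H](C(=C)CO[Si](C)(C)C(C)(C)C)CC(O[Si](C)(C)C)=C1C
F10 | step 20 | p-toluenesulfonylhydrazone of 26 | C=C1CCC[C@@]2(C)C(=NNS(=O)(=O)c3ccc(C)cc3)C[C@H](C(=C)CO[Si](C)(C)C(C)(C)C)C[C@@H]12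
F11 | step 20 | tert-butyldimethylsilyl ether of 29 | C=C1CCC[C@@]2(C)CC[C@H](C(=C)CO[Si](C)(C)C(C)(C)C)C[C@@H]12
A1 | alternative 1 | (7Z,9E)-12-[(tert-butyldimethylsilyl)oxy]-7-methyldodeca-1,7,9-trien-3-one | C=CC(=O)CCC/C(C)=C\C=C\CCO[Si](C)(C)C(C)(C)C
A2 | alternative 1 | cis-fused 10-methyl-oct-8-alin-4-one with the 2-silyloxyethyl group at C7 | O=C1CCC[C@@]2(C)C=C[C@H](CCO[Si](C)(C)C(C)(C)C)C[C@@H]12
A3 | alternative 2 | (Z)-triene: tert-butyl{[(3Z)-4-[(6S)-2,6-dimethylcyclohex-1-en-1-yl]buta-1,3-dien-2-yl]oxy}dimethylsilane | C=C(O[Si](C)(C)C(C)(C)C)/C=C\C1=C(C)CCC[C@@H]1C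
A4 | alternative 2 | cis-4,10-dimethyl-hexahydronaphthalene 8-silyl dienol ether | CC(C)(C)[Si](C)(C)OC1=CC=C2[C@@H](C)CCC[C@]2(C)C1
A5 | alternative 3 | methyl 2-[(2S,4aS,8aS)-4a-methyl-8-methylidenedecahydronaphthalen-2-yl]acetate | C=C1CCC[C@@]2(C)CC[C@H](CC(=O)OC)C[C@@H]12
A6 | alternative 3 | lactone 13 carrying at C11' a trimethylsilyloxy group (α) and a 2-iodoethyl group | ICC[C@]1(O[Si](C)(C)C)C(=O)O[C@@H]2C[C@@]3(C)CCC[C@H](C)C3=C[C@@H]21
A7 | alternative 3 | spiro bis-lactone (12-oxo analogue of the target with saturated C11) | C=C1CCC[C@@]2(C)CC[C@H](C3C(=O)O[C@@]4(CC3)C(=O)O[C@@H]3C[C@@]5(C)CCC[C@H](C)C5=C[C@@H]34)C[C@@H]12
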